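## Retrosynthetic overview

1. Kurarinol ⇐ its tris-MOM ether (acid methanolysis last); the (2S) centre is fixed on the closed flavanone by a catalyst-controlled transfer-hydrogenation resolution of the C2 epimer pair.
2. Rings A and B are bought arenes; ring C is the only ring built and is closed last, by oxa-Michael addition of a 2'-hydroxychalcone.
3. Key C2–C3 bond: intermolecular Claisen–Schmidt aldol condensation of the ring A methyl ketone (side chain complete) with ring B 2,4-bis(methoxymethoxy)benzaldehyde.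
4. Ring A ketone ⇐ ortho-lithiation/acetylation of a symmetric 2,6-bis(MOM)-4-methoxyphenyl unit carrying the side chain; the MOM group ortho to the carbonyl is then removed selectively.
5. Side-chain (R) centre ⇐ Evans alkylation of an N-(3-arylpropanoyl)oxazolidinone with prenyl bromide; acyl carbon → isopropenyl (Weinreb amide, MeMgBr, Wittig), prenyl alkene → tertiary alcohol (Mukaiyama hydration); arylpropanoic acid ⇐ 5-methoxyresorcinol.

Assumption: the three numbered starting materials and all unnumbered reagents are bought from catalogues; "cheap" is read as a few euros per gram or less.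

## Route

Step 1
Reactants: 1 5-methoxyresorcinol (3,5-dihydroxyanisole)
Product: 2 bis-MOM ether 1-methoxy-3,5-bis(methoxymethoxy)benzene
Conditions: NaH, DMF, 0 °C; MOMCl, 0 °C → rt
Reagents that add atoms: chloromethyl methyl ether (MOMCl), COCCl
Why: Double Williamson O-alkylation of the phenoxides installs two base-stable MOM acetals that also serve as directing groups for the later ortho-lithiations.

Step 2
Reactants: 2 bis-MOM ether
Product: 4 aldehyde 4-methoxy-2,6-bis(methoxymethoxy)benzaldehyde, via aryllithium 3 (not isolated)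
Conditions: n-BuLi, THF, 0 °C, 1 h; DMF, 0 °C → rt; H2O
Reagents that add atoms: N,N-dimethylformamide, CN(C)C=O
Why: Directed ortho-metalation takes place at the carbon flanked by the two OMOM groups (cooperative chelation, stronger directors than OMe) and the aryllithium is formylated by DMF.

Step 3
Reactants: 4 aldehyde
Product: 5 cinnamate ethyl (2E)-3-[4-methoxy-2,6-bis(methoxymethoxy)phenyl]prop-2-enoate
Conditions: (EtO)2P(O)CH2CO2Et, NaH, THF, 0 °C → rt
Reagents that add atoms: triethyl phosphonoacetate, CCOC(=O)CP(=O)(OCC)OCC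
Why: Horner–Wadsworth–Emmons olefination of the non-enolisable aldehyde gives the E-alkene under thermodynamic control.

Step 4
Reactants: 5 cinnamate
Product: 6 ester ethyl 3-[4-methoxy-2,6-bis(methoxymethoxy)phenyl]propanoate
Conditions: H2 (1 atm), Pd/C (10 wt %), EtOAc, rt
Reagents that add atoms: none
Why: Heterogeneous catalytic hydrogenation saturates the conjugated alkene while aryl MOM ethers and the ester are inert.

Step 5
Reactants: 6 ester
Product: 7 acid 3-[4-methoxy-2,6-bis(methoxymethoxy)phenyl]propanoic acid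
Conditions: LiOH, THF/MeOH/H2O, rt; 1 M HCl to pH 4, 0 °C
Reagents that add atoms: lithium hydroxide, [Li+].[OH-]
Why: Ester saponification; the MOM acetals are stable to base and survive the brief cold acidification.

Step 6
Reactants: 7 acid; 8 (4R)-4-benzyl-1,3-oxazolidin-2-one
Product: 10 imide (4R)-4-benzyl-3-{3-[4-methoxy-2,6-bis(methoxymethoxy)phenyl]propanoyl}-1,3-oxazolidin-2-one, via mixed pivalic anhydride 9 (not isolated)
Conditions: PivCl, Et3N, THF, −20 °C; then 8, LiCl, −20 °C → rt
Reagents that add atoms: none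
Why: N-acylation of the auxiliary through the mixed anhydride, which is attacked at the less hindered (non-pivaloyl) carbonyl.

Step 7
Reactants: 10 imide
Product: 12 alkylated imide (4R)-4-benzyl-3-[(2R)-2-{[4-methoxy-2,6-bis(methoxymethoxy)phenyl]methyl}-5-methylhex-4-enoyl]-1,3-oxazolidin-2-one, via sodium Z-enolate 11 (not isolated)
Conditions: NaN(SiMe3)2, THF, −78 °C; prenyl bromide, −78 → −40 °C
Reagents that add atoms: prenyl bromide (1-bromo-3-methylbut-2-ene), CC(C)=CCBr
Why: Evans asymmetric alkylation: the chelated Z-enolate is alkylated on the face opposite the benzyl group of the (R)-auxiliary, which sets the (R) side-chain centre (typically >95:5, minor diastereomer removed by chromatography).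

Step 8
Reactants: 12 alkylated imide
Product: 14 acid (2R)-2-{[4-methoxy-2,6-bis(methoxymethoxy)phenyl]methyl}-5-methylhex-4-enoic acid, via lithium peroxycarboxylate 13 (not isolated)
Conditions: LiOH, H2O2, THF/H2O, 0 °C; Na2SO3; 1 M HCl to pH 4
Reagents that add atoms: hydrogen peroxide, OO
Why: Hydroperoxide attacks the exocyclic imide carbonyl selectively (nucleophilic acyl substitution), so the auxiliary is released without epimerising the α-centre.

Step 9
Reactants: 14 acid
Product: 16 Weinreb amide (2R)-N-methoxy-2-{[4-methoxy-2,6-bis(methoxymethoxy)phenyl]methyl}-N,5-dimethylhex-4-enamide, via acyl imidazolide 15 (not isolated)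
Conditions: CDI, CH2Cl2, rt; MeNHOMe·HCl, rt
Reagents that add atoms: N,O-dimethylhydroxylamine hydrochloride, CNOC.Cl
Why: Amide coupling through the acyl imidazolide, a mild activation that does not racemise an α,α-dialkyl acid.

Step 10
Reactants: 16 Weinreb amide
Product: 17 methyl ketone (3R)-3-{[4-methoxy-2,6-bis(methoxymethoxy)phenyl]methyl}-6-methylhept-5-en-2-one
Conditions: MeMgBr, THF, 0 °C; H2O
Reagents that add atoms: methylmagnesium bromide, C[Mg]Br
Why: Weinreb ketone synthesis: the N-methoxy-N-methylamide takes up exactly one methyl nucleophile, so the reaction stops at the ketone.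

Step 11
Reactants: 17 methyl ketone
Product: 18 hydroxy ketone (3R)-6-hydroxy-3-{[4-methoxy-2,6-bis(methoxymethoxy)phenyl]methyl}-6-methylheptan-2-one
Conditions: Co(acac)2 (20 mol %), PhSiH3, O2 (1 atm), THF, rt
Reagents that add atoms: dioxygen, O=O
Why: Mukaiyama hydration (hydrogen-atom transfer from a cobalt hydride, O2 trapping of the tertiary radical) gives the Markovnikov tertiary alcohol from the only alkene present at this stage.

Step 12
Reactants: 18 hydroxy ketone
Product: 19 alkene (5R)-5-{[4-methoxy-2,6-bis(methoxymethoxy)phenyl]methyl}-2,6-dimethylhept-6-en-2-ol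
Conditions: Ph3PCH3Br, KN(SiMe3)2 (excess), THF, 0 °C; then 18, 0 °C → rt
Reagents that add atoms: methyltriphenylphosphonium bromide, C[P+](c1ccccc1)(c1ccccc1)c1ccccc1.[Br-]
Why: Wittig methylenation turns the methyl ketone into the isopropenyl group; the salt-free ylide adds faster than it deprotonates the hindered methine, so the stereocentre is kept.

Step 13
Reactants: 19 alkene
Product: 21 acetophenone 1-{3-[(2R)-5-hydroxy-5-methyl-2-(prop-1-en-2-yl)hexyl]-6-methoxy-2,4-bis(methoxymethoxy)phenyl}ethan-1-one, via dilithio species 20 (not isolated)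
Conditions: n-BuLi (2.3 equiv), THF, 0 °C, 1 h; MeC(O)N(OMe)Me, −78 °C → rt; H2O
Reagents that add atoms: N-methoxy-N-methylacetamide, CON(C)C(C)=O
Why: After O-lithiation of the alcohol, directed ortho-metalation occurs at one of the two equivalent ring positions between OMOM and OMe, and the aryllithium is acylated once by the Weinreb amide.

Step 14
Reactants: 21 acetophenone
Product: 22 hydroxyacetophenone 1-{2-hydroxy-3-[(2R)-5-hydroxy-5-methyl-2-(prop-1-en-2-yl)hexyl]-6-methoxy-4-(methoxymethoxy)phenyl}ethan-1-one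
Conditions: HCl (0.3 M in MeOH), 0 °C → rt, followed by TLC
Reagents that add atoms: none
Why: Acid-catalysed acetal methanolysis is fastest for the MOM ether ortho to the acetyl group (carbonyl-assisted departure, hydrogen-bonded phenol product, relief of crowding), so the 4-MOM ether, the tertiary alcohol and the isopropenyl group survive the short mild exposure.

Step 15
Reactants: 23 2,4-dihydroxybenzaldehyde
Product: 24 ring B aldehyde 2,4-bis(methoxymethoxy)benzaldehyde
Conditions: NaH, DMF, 0 °C; MOMCl, 0 °C → rt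
Reagents that add atoms: chloromethyl methyl ether (MOMCl), COCCl
Why: Williamson O-alkylation of both phenoxides gives a base-stable, non-enolisable aldol acceptor.

Step 16
Reactants: 22 hydroxyacetophenone; 24 ring B aldehyde
Product: 26 chalcone (2E)-3-[2,4-bis(methoxymethoxy)phenyl]-1-{2-hydroxy-3-[(2R)-5-hydroxy-5-methyl-2-(prop-1-en-2-yl)hexyl]-6-methoxy-4-(methoxymethoxy)phenyl}prop-2-en-1-one, via aldol adduct 25 (not isolated)
Conditions: KOH (50% aq), EtOH, rt, 48 h
Reagents that add atoms: none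
Why: Claisen–Schmidt crossed aldol condensation: only the methyl ketone can enolise, the aldehyde is the only electrophile, and E1cB dehydration of the aldol gives the E-enone, forming the C2–C3 bond that joins the two halves.

Step 17
Reactants: 26 chalcone
Product: 27 flavanone 2-[2,4-bis(methoxymethoxy)phenyl]-8-[(2R)-5-hydroxy-5-methyl-2-(prop-1-en-2-yl)hexyl]-5-methoxy-7-(methoxymethoxy)-2,3-dihydro-4H-chromen-4-one as a 1:1 mixture of C2 epimers
Conditions: NaOAc, EtOH, reflux, 24–48 h
Reagents that add atoms: none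
Why: Intramolecular oxa-Michael addition of the phenoxide closes ring C; the remote side-chain centre exerts no control, so both C2 epimers form.

Step 18
Reactants: 27 flavanone epimer mixture
Product: 28 (2S)-flavanone (2S)-2-[2,4-bis(methoxymethoxy)phenyl]-8-[(2R)-5-hydroxy-5-methyl-2-(prop-1-en-2-yl)hexyl]-5-methoxy-7-(methoxymethoxy)-2,3-dihydro-4H-chromen-4-one
Conditions: RhCl(Cp*)[(R,R)-TsDPEN] (1 mol %), HCO2H/Et3N (5:2), EtOAc, rt, stopped near 50% conversion
Reagents that add atoms: none
Why: Noyori-type asymmetric transfer hydrogenation used as a kinetic resolution: the (R,R)-catalyst delivers hydride to make a (4R)-alcohol trans to the 2-aryl group, so only the (2R)-epimer is matched and is reduced to the cis-(2R,4R)-flavan-4-ol, while the (2S)-ketone stays and is isolated by chromatography.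

Step 19
Reactants: 28 (2S)-flavanone
Product: 29 kurarinol (2S)-2-(2,4-dihydroxyphenyl)-7-hydroxy-8-[(2R)-5-hydroxy-5-methyl-2-(prop-1-en-2-yl)hexyl]-5-methoxy-2,3-dihydro-4H-chromen-4-one
Conditions: 3 M aq HCl/MeOH (1:4), 40 °C, 1–2 h
Reagents that add atoms: none
Why: Acid-catalysed acetal methanolysis removes the three aryl MOM groups under conditions known to spare prenyl-type alkenes and the C2 configuration of flavanones; the aryl methyl ether is untouched.

## Compound list

1 | 5-methoxyresorcinol (3,5-dihydroxyanisole) | COc1cc(O)cc(O)c1 | starting material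
2 | 1-methoxy-3,5-bis(methoxymethoxy)benzene | COc1cc(OCOC)cc(OCOC)c1 | intermediate
3 | [4-methoxy-2,6-bis(methoxymethoxy)phenyl]lithium | [Li]c1c(OCOC)cc(OC)cc1OCOC | intermediate (not isolated)
4 | 4-methoxy-2,6-bis(methoxymethoxy)benzaldehyde | O=Cc1c(OCOC)cc(OC)cc1OCOC | intermediate
5 | ethyl (2E)-3-[4-methoxy-2,6-bis(methoxymethoxy)phenyl]prop-2-enoate | CCOC(=O)/C=C/c1c(OCOC)cc(OC)cc1OCOC | intermediate
6 | ethyl 3-[4-methoxy-2,6-bis(methoxymethoxy)phenyl]propanoate | CCOC(=O)CCc1c(OCOC)cc(OC)cc1OCOC | intermediate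
7 | 3-[4-methoxy-2,6-bis(methoxymethoxy)phenyl]propanoic acid | OC(=O)CCc1c(OCOC)cc(OC)cc1OCOC | intermediate
8 | (4R)-4-benzyl-1,3-oxazolidin-2-one | O=C1N[C@H](Cc2ccccc2)CO1 | starting material
9 | mixed anhydride of 7 with pivalic acid | CC(C)(C)C(=O)OC(=O)CCc1c(OCOC)cc(OC)cc1OCOC | intermediate (not isolated)
10 | (4R)-4-benzyl-3-{3-[4-methoxy-2,6-bis(methoxymethoxy)phenyl]propanoyl}-1,3-oxazolidin-2-one | O=C(CCc1c(OCOC)cc(OC)cc1OCOC)N1C(=O)OC[C@H]1Cc1ccccc1 | intermediate
11 | sodium (Z)-enolate of 10 | [Na+].[O-]/C(=C\Cc1c(OCOC)cc(OC)cc1OCOC)N1C(=O)OC[C@H]1Cc1ccccc1 | intermediate (not isolated)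
12 | (4R)-4-benzyl-3-[(2R)-2-{[4-methoxy-2,6-bis(methoxymethoxy)phenyl]methyl}-5-methylhex-4-enoyl]-1,3-oxazolidin-2-one | O=C([C@H](CC=C(C)C)Cc1c(OCOC)cc(OC)cc1OCOC)N1C(=O)OC[C@H]1Cc1ccccc1 | intermediate
13 | lithium (2R)-2-{[4-methoxy-2,6-bis(methoxymethoxy)phenyl]methyl}-5-methylhex-4-eneperoxoate | [Li+].[O-]OC(=O)[C@H](CC=C(C)C)Cc1c(OCOC)cc(OC)cc1OCOC | intermediate (not isolated)
14 | (2R)-2-{[4-methoxy-2,6-bis(methoxymethoxy)phenyl]methyl}-5-methylhex-4-enoic acid | OC(=O)[C@H](CC=C(C)C)Cc1c(OCOC)cc(OC)cc1OCOC | intermediate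
15 | acyl imidazolide of 14, (2R)-1-(imidazol-1-yl)-2-{[4-methoxy-2,6-bis(methoxymethoxy)phenyl]methyl}-5-methylhex-4-en-1-one | O=C([C@H](CC=C(C)C)Cc1c(OCOC)cc(OC)cc1OCOC)n1ccnc1 | intermediate (not isolated)
16 | (2R)-N-methoxy-2-{[4-methoxy-2,6-bis(methoxymethoxy)phenyl]methyl}-N,5-dimethylhex-4-enamide | CON(C)C(=O)[C@H](CC=C(C)C)Cc1c(OCOC)cc(OC)cc1OCOC | intermediate
17 | (3R)-3-{[4-methoxy-2,6-bis(methoxymethoxy)phenyl]methyl}-6-methylhept-5-en-2-one | CC(=O)[C@H](CC=C(C)C)Cc1c(OCOC)cc(OC)cc1OCOC | intermediate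
18 | (3R)-6-hydroxy-3-{[4-methoxy-2,6-bis(methoxymethoxy)phenyl]methyl}-6-methylheptan-2-one | CC(=O)[C@H](CCC(C)(C)O)Cc1c(OCOC)cc(OC)cc1OCOC | intermediate
19 | (5R)-5-{[4-methoxy-2,6-bis(methoxymethoxy)phenyl]methyl}-2,6-dimethylhept-6-en-2-ol | C=C(C)[C@H](CCC(C)(C)O)Cc1c(OCOC)cc(OC)cc1OCOC | intermediate
20 | O,C-dilithio derivative of 19 (lithium alkoxide, aryllithium between OMOM and OMe) | C=C(C)[C@H](CCC(C)(C)O[Li])Cc1c(OCOC)cc(OC)c([Li])c1OCOC | intermediate (not isolated)
21 | 1-{3-[(2R)-5-hydroxy-5-methyl-2-(prop-1-en-2-yl)hexyl]-6-methoxy-2,4-bis(methoxymethoxy)phenyl}ethan-1-one | C=C(C)[C@H](CCC(C)(C)O)Cc1c(OCOC)cc(OC)c(C(C)=O)c1OCOC | intermediate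
22 | 1-{2-hydroxy-3-[(2R)-5-hydroxy-5-methyl-2-(prop-1-en-2-yl)hexyl]-6-methoxy-4-(methoxymethoxy)phenyl}ethan-1-one | C=C(C)[C@H](CCC(C)(C)O)Cc1c(OCOC)cc(OC)c(C(C)=O)c1O | intermediate
23 | 2,4-dihydroxybenzaldehyde | O=Cc1ccc(O)cc1O | starting material
24 | 2,4-bis(methoxymethoxy)benzaldehyde | O=Cc1ccc(OCOC)cc1OCOC | intermediate
25 | aldol adduct 3-[2,4-bis(methoxymethoxy)phenyl]-3-hydroxy-1-{2-hydroxy-3-[(2R)-5-hydroxy-5-methyl-2-(prop-1-en-2-yl)hexyl]-6-methoxy-4-(methoxymethoxy)phenyl}propan-1-one (both carbinol configurations) | C=C(C)[C@H](CCC(C)(C)O)Cc1c(OCOC)cc(OC)c(C(=O)CC(O)c2ccc(OCOC)cc2OCOC)c1O | intermediate (not isolated)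
26 | (2E)-3-[2,4-bis(methoxymethoxy)phenyl]-1-{2-hydroxy-3-[(2R)-5-hydroxy-5-methyl-2-(prop-1-en-2-yl)hexyl]-6-methoxy-4-(methoxymethoxy)phenyl}prop-2-en-1-one | C=C(C)[C@H](CCC(C)(C)O)Cc1c(OCOC)cc(OC)c(C(=O)/C=C/c2ccc(OCOC)cc2OCOC)c1O | intermediate
27 | 2-[2,4-bis(methoxymethoxy)phenyl]-8-[(2R)-5-hydroxy-5-methyl-2-(prop-1-en-2-yl)hexyl]-5-methoxy-7-(methoxymethoxy)-2,3-dihydro-4H-chromen-4-one, about 1:1 (2S)/(2R), C2 left open in the SMILES | C=C(C)[C@H](CCC(C)(C)O)Cc1c(OCOC)cc(OC)c2c1OC(c1ccc(OCOC)cc1OCOC)CC2=O | intermediate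
28 | (2S)-2-[2,4-bis(methoxymethoxy)phenyl]-8-[(2R)-5-hydroxy-5-methyl-2-(prop-1-en-2-yl)hexyl]-5-methoxy-7-(methoxymethoxy)-2,3-dihydro-4H-chromen-4-one | C=C(C)[C@H](CCC(C)(C)O)Cc1c(OCOC)cc(OC)c2c1O[C@H](c1ccc(OCOC)cc1OCOC)CC2=O | intermediate
29 | kurarinol, (2S)-2-(2,4-dihydroxyphenyl)-7-hydroxy-8-[(2R)-5-hydroxy-5-methyl-2-(prop-1-en-2-yl)hexyl]-5-methoxy-2,3-dihydro-4H-chromen-4-one | C=C(C)[C@H](CCC(C)(C)O)Cc1c(O)cc(OC)c2c1O[C@H](c1ccc(O)cc1O)CC2=O | target

## Step count and risks

Total step count: 19. Longest linear sequence: 18 steps (steps 1 to 14 and 16 to 19, from 1 to 29); step 15 is the single step of the second branch.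

The three steps most likely to fail are steps 14, 18 and 19.

The selective removal of one MOM group in step 14 may not discriminate well enough between the 2-O and 4-O acetals. The fallback sets out from 21 and removes both MOM ethers (3 M HCl/MeOH, 40 °C) to give 1-{2,4-dihydroxy-3-[(2R)-5-hydroxy-5-methyl-2-(prop-1-en-2-yl)hexyl]-6-methoxyphenyl}ethan-1-one F1. Only the 4-hydroxyl is then re-protected (MOMCl 1.05 equiv, iPr2NEt, CH2Cl2, 0 °C), because the 2-hydroxyl is tied up in a hydrogen bond to the ketone; this comes back to the route at 22.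

The kinetic resolution in step 18 may be too slow or too unselective, since the substrate has an ortho-substituted ring B and a crowded ketone. The fallback sets out from 27 and separates the two C2 epimers physically by preparative HPLC on a polysaccharide chiral stationary phase (amylose tris(3,5-dimethylphenylcarbamate), hexane/iPrOH), a separation that is routine for flavanone C2 antipodes, and comes back at 28. The unwanted (2R)-epimer is re-equilibrated with NaOAc in refluxing EtOH through chalcone 26 and recycled; no new compound is made, F0.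

The Brønsted-acid deprotection in step 19 may damage the tertiary alcohol or let the 7-hydroxyl add to the isopropenyl group. The fallback sets out from 28 and uses a silyl-transfer deprotection instead: TMSOTf/2,2'-bipyridyl in CH2Cl2 at 0 °C converts the three aryl MOM ethers, and the tertiary alcohol, into trimethylsilyl ethers. This gives (2S)-2-[2,4-bis(trimethylsilyloxy)phenyl]-5-methoxy-8-[(2R)-5-methyl-2-(prop-1-en-2-yl)-5-(trimethylsilyloxy)hexyl]-7-(trimethylsilyloxy)-2,3-dihydro-4H-chromen-4-one F2, which is desilylated with citric acid in aqueous MeOH at rt and comes back at 29.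

Further compounds
F1 | step 14 | 1-{2,4-dihydroxy-3-[(2R)-5-hydroxy-5-methyl-2-(prop-1-en-2-yl)hexyl]-6-methoxyphenyl}ethan-1-one | C=C(C)[C@H](CCC(C)(C)O)Cc1c(O)cc(OC)c(C(C)=O)c1O
F0 | step 18 | none | none
F2 | step 19 | (2S)-2-[2,4-bis(trimethylsilyloxy)phenyl]-5-methoxy-8-[(2R)-5-methyl-2-(prop-1-en-2-yl)-5-(trimethylsilyloxy)hexyl]-7-(trimethylsilyloxy)-2,3-dihydro-4H-chromen-4-one | C=C(C)[C@H](CCC(C)(C)O[Si](C)(C)C)Cc1c(O[Si](C)(C)C)cc(OC)c2c1O[C@H](c1ccc(O[Si](C)(C)C)cc1O[Si](C)(C)C)CC2=O
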